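**Strategy.** Ring B is a hexasubstituted benzene whose oxygen-bearing carbons C5, C7 and C8a alternate with the carbon-bearing C4a, C6 and C8, so it is cut into three oxygenated alkynes: C5≡C4a (ethoxy ynone), C8a≡C8 (tertiary alkynyl ether) and C6≡C7 (siloxypropyne). The first two are already linked through C4–C3–C2–O1 of ring C in diyne 22, which also carries the MOM-protected ring A on the C8 methylene. One rhodium-catalysed (2+2+2) cycloaddition of 22 with siloxyalkyne 26 should form C4a–C8a, C5–C6 and C7–C8 and close rings B and C together; desilylation, BCl3 deprotection and isobutyrylation of the free ring A carbon then complete the target.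

Key step: step 12

Remark on the chemistry: the target is achiral; carbinol 21 is racemic and its centre is erased in step 10. Alkynyl ethers 16, 17, 18, 21 and 22 are kept at or below 25 °C and purified on triethylamine-deactivated silica, because they hydrate in acid and fragment to ketenes when heated. The carbonyl of the tether is introduced only after the organolithium step, at the alcohol oxidation level, so that n-BuLi never meets an ester or amide.

**Route**

Step 1
Reactants: 1 2-methylphloroglucinol
Product: 2 2-methyl-1,3,5-tris(methoxymethoxy)benzene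
Conditions: MOMCl (3.6 equiv), i-Pr2NEt (4.5 equiv), DMF, 0→23 °C
Reagents that add atoms: chloromethyl methyl ether (MOMCl), COCCl
Why: Williamson-type O-alkylation of the three phenols with the hard electrophile MOMCl should favour O- over C-alkylation and give the tris-acetal (MOM protection).

Step 2
Reactants: 2 2-methyl-1,3,5-tris(methoxymethoxy)benzene
Product: 5 [3-methyl-2,4,6-tris(methoxymethoxy)phenyl]methanol, via aryllithium 3 (not isolated), via aldehyde 4 (not isolated)
Conditions: n-BuLi, THF, 0 °C; DMF, 0 °C; then MeOH, NaBH4, 0 °C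
Reagents that add atoms: N,N-dimethylformamide, CN(C)C=O
Why: Directed ortho-metalation at a ring position flanked by two MOM ethers (the two free positions are equivalent), formylation of the aryllithium with DMF and in situ borohydride reduction should deliver the benzylic alcohol in one pot.

Step 3
Reactants: 5 [3-methyl-2,4,6-tris(methoxymethoxy)phenyl]methanol
Product: 7 2-(bromomethyl)-4-methyl-1,3,5-tris(methoxymethoxy)benzene, via benzyl mesylate 6 (not isolated)
Conditions: Ms2O, i-Pr2NEt, LiBr, THF, −20→0 °C; cold filtration through basic alumina, used at once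
Reagents that add atoms: lithium bromide, [Li+].[Br-]
Why: Sulfonylation followed by SN2 displacement with bromide under non-acidic conditions should spare the MOM acetals, and the easily ionised bromide is consumed immediately in step 6.

Step 4
Reactants: 8 3-methylbutane-1,3-diol
Product: 9 2-methyl-4-[(triisopropylsilyl)oxy]butan-2-ol
Conditions: TIPSCl, imidazole, CH2Cl2, 0→23 °C
Reagents that add atoms: triisopropylsilyl chloride, CC(C)[Si](Cl)(C(C)C)C(C)C
Why: Selective silyl ether protection of the primary over the tertiary hydroxyl on steric grounds, with the bulky triisopropylsilyl group chosen so that 1,5 oxygen-to-oxygen silyl transfer to the tertiary alkoxide in step 5 should be slow.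

Step 5
Reactants: 9 2-methyl-4-[(triisopropylsilyl)oxy]butan-2-ol; 10 trichloroethylene
Product: 13 {3-[(E)-1,2-dichloroethenyl]oxy-3-methylbutoxy}triisopropylsilane, via potassium alkoxide 11 (not isolated), via dichloroacetylene 12 (not isolated)
Conditions: KH, THF, 0 °C (brief); Cl2C=CHCl, −50→23 °C
Reagents that add atoms: none
Why: Established trichloroethylene route to 1,2-dichlorovinyl ethers, in which the alkoxide dehydrochlorinates trichloroethylene to dichloroacetylene and then adds to it in anti fashion (nucleophilic addition to a haloalkyne), the E geometry being of no later consequence.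

Step 6
Reactants: 13 {3-[(E)-1,2-dichloroethenyl]oxy-3-methylbutoxy}triisopropylsilane; 7 2-(bromomethyl)-4-methyl-1,3,5-tris(methoxymethoxy)benzene
Product: 16 triisopropyl[3-methyl-3-({3-[3-methyl-2,4,6-tris(methoxymethoxy)phenyl]prop-1-yn-1-yl}oxy)butoxy]silane, via chloroalkynyl ether 14 (not isolated), via lithium acetylide 15 (not isolated)
Conditions: n-BuLi (2.05 equiv), THF, −78→−40 °C; then 7 (0.8 equiv), DMPU, −78→0 °C
Reagents that add atoms: none
Why: Dehydrochlorination and chlorine–lithium exchange by two equivalents of n-BuLi should give the lithium alkoxyacetylide, whose SN2 alkylation by the activated benzylic bromide forms the C8–CH2 bond while no carbonyl group is yet present.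

Step 7
Reactants: 16 triisopropyl[3-methyl-3-({3-[3-methyl-2,4,6-tris(methoxymethoxy)phenyl]prop-1-yn-1-yl}oxy)butoxy]silane
Product: 17 3-methyl-3-({3-[3-methyl-2,4,6-tris(methoxymethoxy)phenyl]prop-1-yn-1-yl}oxy)butan-1-ol
Conditions: TBAF, THF, 0→23 °C
Reagents that add atoms: none
Why: Fluoride-mediated desilylation of the primary silyl ether is basic and acid-free, so the alkynyl ether and the MOM acetals should survive.

Step 8
Reactants: 17 3-methyl-3-({3-[3-methyl-2,4,6-tris(methoxymethoxy)phenyl]prop-1-yn-1-yl}oxy)butan-1-ol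
Product: 18 3-methyl-3-({3-[3-methyl-2,4,6-tris(methoxymethoxy)phenyl]prop-1-yn-1-yl}oxy)butanal
Conditions: Dess–Martin periodinane, NaHCO3, CH2Cl2, 0 °C; used crude
Reagents that add atoms: none
Why: Dess–Martin oxidation buffered with NaHCO3 should stop at the aldehyde and keep the medium free of acid that would hydrate the alkynyl ether.

Step 9
Reactants: 18 3-methyl-3-({3-[3-methyl-2,4,6-tris(methoxymethoxy)phenyl]prop-1-yn-1-yl}oxy)butanal; 19 ethoxyacetylene
Product: 21 rac-1-ethoxy-5-methyl-5-({3-[3-methyl-2,4,6-tris(methoxymethoxy)phenyl]prop-1-yn-1-yl}oxy)hex-1-yn-3-ol, via lithium ethoxyacetylide 20 (not isolated)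
Conditions: 19, n-BuLi, THF, −78 °C; then 18, −78 °C; H2O, −78→0 °C
Reagents that add atoms: none
Why: 1,2-Addition of a lithium acetylide to an aldehyde at −78 °C, in which the weakly basic acetylide should not trigger β-elimination and the new carbinol centre forms without control as a racemate that step 10 erases.

Step 10
Reactants: 21 rac-1-ethoxy-5-methyl-5-({3-[3-methyl-2,4,6-tris(methoxymethoxy)phenyl]prop-1-yn-1-yl}oxy)hex-1-yn-3-ol
Product: 22 1-ethoxy-5-methyl-5-({3-[3-methyl-2,4,6-tris(methoxymethoxy)phenyl]prop-1-yn-1-yl}oxy)hex-1-yn-3-one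
Conditions: MnO2 (activated, excess), CH2Cl2, 0→23 °C; used promptly
Reagents that add atoms: none
Why: Oxidation of a propargylic alcohol with activated MnO2 is neutral and should give the push–pull alkoxy ynone without the acid that would cause Meyer–Schuster rearrangement.

Step 11
Reactants: 23 propyne
Product: 26 triisopropyl(prop-1-yn-1-yloxy)silane, via propynyllithium 24 (not isolated), via lithium ynolate 25 (not isolated)
Conditions: n-BuLi, THF, −78 °C; LiOO-t-Bu (from t-BuOOH, LiHMDS), −78→0 °C; TIPSOTf, −78→0 °C
Reagents that add atoms: tert-butyl hydroperoxide, CC(C)(C)OO; triisopropylsilyl trifluoromethanesulfonate, CC(C)[Si](OS(=O)(=O)C(F)(F)F)(C(C)C)C(C)C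
Why: Oxidation of a lithium acetylide by lithium tert-butyl peroxide gives the lithium ynolate, which the bulky silyl triflate should trap on oxygen (O-silylation of an ynolate) to give the siloxyalkyne.

Step 12
Reactants: 22 1-ethoxy-5-methyl-5-({3-[3-methyl-2,4,6-tris(methoxymethoxy)phenyl]prop-1-yn-1-yl}oxy)hex-1-yn-3-one; 26 triisopropyl(prop-1-yn-1-yloxy)silane
Product: 27 5-ethoxy-2,2,6-trimethyl-8-{[3-methyl-2,4,6-tris(methoxymethoxy)phenyl]methyl}-7-[(triisopropylsilyl)oxy]chroman-4-one
Conditions: [Rh(cod)2]BF4 (10 mol %), rac-BINAP (10 mol %), H2 then Ar (catalyst activation); 26 (3 equiv), slow addition of 22, CH2Cl2, 0→23 °C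
Reagents that add atoms: none
Why: Proposed new method: the hydrogen-activated cationic monovalent rhodium–bisphosphine complex should bind both alkynes of 22 and undergo oxidative cyclisation to a bicyclic rhodacyclopentadiene (trivalent rhodium), forming C4a–C8a and closing ring C as a six-membered ring through the C4–C3–C2–O1 tether; insertion of 26 into a Rh–C bond and reductive elimination then form C5–C6 and C7–C8 and close ring B as the benzene ring of a formal (2+2+2) cycloaddition. The closest known reaction type is the cationic monovalent rhodium/BINAP-type cyclotrimerisation of tethered diynes with alkynyl ethers or ynamides to hexasubstituted benzenes; what is untested is a 1,7-diyne that combines a push–pull alkoxy ynone with a tertiary alkynyl ether, and a siloxyalkyne as third component. No stereocentre is created. The constitution of rings B and C is fixed by the tether, so the only selectivity needed is the orientation of 26, which the polarity match of its nucleophilic methyl-bearing carbon with electrophilic C5 and of its siloxy-bearing carbon with nucleophilic C8 should secure. Slow addition of 22 to excess 26 at or below 23 °C should suppress diyne self-reaction, Lewis-acid-induced alkynyl ether–carbonyl metathesis and the retro-ene fragmentation of the tertiary alkynyl ether to a ketene.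

Step 13
Reactants: 27 5-ethoxy-2,2,6-trimethyl-8-{[3-methyl-2,4,6-tris(methoxymethoxy)phenyl]methyl}-7-[(triisopropylsilyl)oxy]chroman-4-one
Product: 28 5-ethoxy-7-hydroxy-2,2,6-trimethyl-8-{[3-methyl-2,4,6-tris(methoxymethoxy)phenyl]methyl}chroman-4-one
Conditions: TBAF, AcOH, THF, 0→23 °C
Reagents that add atoms: none
Why: Fluoride-mediated desilylation of the aryl silyl ether, with acetic acid buffering the resulting phenoxide, should leave the acetals, the ethyl ether and the chromanone untouched.

Step 14
Reactants: 28 5-ethoxy-7-hydroxy-2,2,6-trimethyl-8-{[3-methyl-2,4,6-tris(methoxymethoxy)phenyl]methyl}chroman-4-one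
Product: 29 5,7-dihydroxy-2,2,6-trimethyl-8-[(2,4,6-trihydroxy-3-methylphenyl)methyl]chroman-4-one
Conditions: BCl3 (excess), CH2Cl2, −78→0 °C; then MeOH, −78 °C→23 °C; under Ar
Reagents that add atoms: none
Why: Lewis-acid ether cleavage, in which BCl3 removes the MOM acetals and, through chelation between the C4 carbonyl and the peri C5 oxygen, the ethyl ether, while the cold methanol quench traps the methoxymethyl fragments as dimethoxymethane before they can alkylate ring A.

Step 15
Reactants: 29 5,7-dihydroxy-2,2,6-trimethyl-8-[(2,4,6-trihydroxy-3-methylphenyl)methyl]chroman-4-one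
Product: 30 5,7-dihydroxy-2,2,6-trimethyl-8-{[2,4,6-trihydroxy-3-methyl-5-(2-methylpropanoyl)phenyl]methyl}chroman-4-one (CNP0186856.0)
Conditions: i-PrCOCl (1.1 equiv), AlCl3 (excess), CH2Cl2/PhNO2, 0→23 °C; then ice-cold 1 M HCl
Reagents that add atoms: isobutyryl chloride, CC(C)C(Cl)=O
Why: Friedel–Crafts C-acylation can only occur at the single unsubstituted aromatic carbon of 29, the ring A position flanked by two hydroxyls, and any aryl ester formed should undergo Fries migration to that same carbon before the acidic work-up frees the aluminium phenoxides.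

**Compound list**

1 | 2-methylphloroglucinol (2-methylbenzene-1,3,5-triol) | Cc1c(O)cc(O)cc1O | starting material
2 | 2-methyl-1,3,5-tris(methoxymethoxy)benzene | Cc1c(OCOC)cc(OCOC)cc1OCOC | intermediate
3 | [3-methyl-2,4,6-tris(methoxymethoxy)phenyl]lithium | [Li]c1c(OCOC)c(C)c(OCOC)cc1OCOC | intermediate (not isolated)
4 | 3-methyl-2,4,6-tris(methoxymethoxy)benzaldehyde | O=Cc1c(OCOC)c(C)c(OCOC)cc1OCOC | intermediate (not isolated)
5 | [3-methyl-2,4,6-tris(methoxymethoxy)phenyl]methanol | OCc1c(OCOC)c(C)c(OCOC)cc1OCOC | intermediate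
6 | [3-methyl-2,4,6-tris(methoxymethoxy)phenyl]methyl methanesulfonate | CS(=O)(=O)OCc1c(OCOC)c(C)c(OCOC)cc1OCOC | intermediate (not isolated)
7 | 2-(bromomethyl)-4-methyl-1,3,5-tris(methoxymethoxy)benzene | BrCc1c(OCOC)c(C)c(OCOC)cc1OCOC | intermediate
8 | 3-methylbutane-1,3-diol | CC(C)(O)CCO | starting material
9 | 2-methyl-4-[(triisopropylsilyl)oxy]butan-2-ol | CC(C)(O)CCO[Si](C(C)C)(C(C)C)C(C)C | intermediate
10 | trichloroethylene | ClC=C(Cl)Cl | starting material
11 | potassium 2-methyl-4-[(triisopropylsilyl)oxy]butan-2-olate | CC(C)([O-])CCO[Si](C(C)C)(C(C)C)C(C)C.[K+] | intermediate (not isolated)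
12 | dichloroacetylene | ClC#CCl | intermediate (not isolated)
13 | {3-[(E)-1,2-dichloroethenyl]oxy-3-methylbutoxy}triisopropylsilane | Cl/C=C(/Cl)OC(C)(C)CCO[Si](C(C)C)(C(C)C)C(C)C | intermediate
14 | [3-(chloroethynyloxy)-3-methylbutoxy]triisopropylsilane | ClC#COC(C)(C)CCO[Si](C(C)C)(C(C)C)C(C)C | intermediate (not isolated)
15 | ({2-methyl-4-[(triisopropylsilyl)oxy]butan-2-yl}oxyethynyl)lithium | [Li]C#COC(C)(C)CCO[Si](C(C)C)(C(C)C)C(C)C | intermediate (not isolated)
16 | triisopropyl[3-methyl-3-({3-[3-methyl-2,4,6-tris(methoxymethoxy)phenyl]prop-1-yn-1-yl}oxy)butoxy]silane | CC(C)[Si](OCCC(C)(C)OC#CCc1c(OCOC)c(C)c(OCOC)cc1OCOC)(C(C)C)C(C)C | intermediate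
17 | 3-methyl-3-({3-[3-methyl-2,4,6-tris(methoxymethoxy)phenyl]prop-1-yn-1-yl}oxy)butan-1-ol | OCCC(C)(C)OC#CCc1c(OCOC)c(C)c(OCOC)cc1OCOC | intermediate
18 | 3-methyl-3-({3-[3-methyl-2,4,6-tris(methoxymethoxy)phenyl]prop-1-yn-1-yl}oxy)butanal | O=CCC(C)(C)OC#CCc1c(OCOC)c(C)c(OCOC)cc1OCOC | intermediate
19 | ethoxyacetylene | CCOC#C | starting material
20 | lithium ethoxyacetylide | CCOC#C[Li] | intermediate (not isolated)
21 | rac-1-ethoxy-5-methyl-5-({3-[3-methyl-2,4,6-tris(methoxymethoxy)phenyl]prop-1-yn-1-yl}oxy)hex-1-yn-3-ol (racemic at C3) | CCOC#CC(O)CC(C)(C)OC#CCc1c(OCOC)c(C)c(OCOC)cc1OCOC | intermediate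
22 | 1-ethoxy-5-methyl-5-({3-[3-methyl-2,4,6-tris(methoxymethoxy)phenyl]prop-1-yn-1-yl}oxy)hex-1-yn-3-one | CCOC#CC(=O)CC(C)(C)OC#CCc1c(OCOC)c(C)c(OCOC)cc1OCOC | intermediate
23 | propyne | CC#C | starting material
24 | prop-1-yn-1-yllithium | CC#C[Li] | intermediate (not isolated)
25 | lithium prop-1-yn-1-olate | CC#C[O-].[Li+] | intermediate (not isolated)
26 | triisopropyl(prop-1-yn-1-yloxy)silane | CC#CO[Si](C(C)C)(C(C)C)C(C)C | intermediate
27 | 5-ethoxy-2,2,6-trimethyl-8-{[3-methyl-2,4,6-tris(methoxymethoxy)phenyl]methyl}-7-[(triisopropylsilyl)oxy]chroman-4-one | CCOc1c(C)c(O[Si](C(C)C)(C(C)C)C(C)C)c(Cc2c(OCOC)c(C)c(OCOC)cc2OCOC)c2OC(C)(C)CC(=O)c12 | intermediate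
28 | 5-ethoxy-7-hydroxy-2,2,6-trimethyl-8-{[3-methyl-2,4,6-tris(methoxymethoxy)phenyl]methyl}chroman-4-one | CCOc1c(C)c(O)c(Cc2c(OCOC)c(C)c(OCOC)cc2OCOC)c2OC(C)(C)CC(=O)c12 | intermediate
29 | 5,7-dihydroxy-2,2,6-trimethyl-8-[(2,4,6-trihydroxy-3-methylphenyl)methyl]chroman-4-one | Cc1c(O)c(Cc2c(O)c(C)c(O)c3c2OC(C)(C)CC3=O)c(O)cc1O | intermediate
30 | 5,7-dihydroxy-2,2,6-trimethyl-8-{[2,4,6-trihydroxy-3-methyl-5-(2-methylpropanoyl)phenyl]methyl}chroman-4-one (CNP0186856.0) | Cc1c(O)c(Cc2c(O)c(C)c(O)c3c2OC(C)(C)CC3=O)c(O)c(C(=O)C(C)C)c1O | target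

**Step count**

Total: 15 steps. Longest linear sequence: 12 steps (steps 1–3, 6–10 and 12–15, from 2-methylphloroglucinol 1).

**Steps most likely to fail**

Step 12 (the step that goes beyond known chemistry). What may go wrong:
- oligomerisation of the siloxyalkyne on rhodium in place of cross-cycloaddition;
- Lewis-acid-induced fragmentation, β-elimination or alkynyl ether–carbonyl metathesis of the diyne before oxidative cyclisation;
- insertion of the third alkyne in the reverse sense.

Fallback (known chemistry): it sets out from 1 and comes back to the route at 30. Compound 1 is condensed with 3-methylbut-2-enoic acid in P2O5/MeSO3H (Friedel–Crafts acylation, then oxa-Michael closure) to give 5,7-dihydroxy-2,2,6-trimethylchroman-4-one F1, which is separated from its 8-methyl isomer. A phenolic Mannich reaction with aqueous formaldehyde and dimethylamine at C8, the only free ring carbon, gives 8-[(dimethylamino)methyl]-5,7-dihydroxy-2,2,6-trimethylchroman-4-one F2. A second portion of 1 is C-acylated with isobutyryl chloride/AlCl3 to 1-(2,4,6-trihydroxy-3-methylphenyl)-2-methylpropan-1-one F3. Heating F2 with F3 in dioxane should expel dimethylamine, generate the ring B ortho-quinone methide and let the free ring carbon of F3 add to it, giving 30 directly.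

Step 6. What may go wrong: ionisation of the very electron-rich benzylic bromide and Friedel–Crafts self-alkylation (or halogen–metal exchange) may outrun C-alkylation by the acetylide.

Fallback: it sets out from 5 and 13 and comes back at 16. Alcohol 5 is converted with MsCl/Et3N/LiCl into the more robust 2-(chloromethyl)-4-methyl-1,3,5-tris(methoxymethoxy)benzene F4. Acetylide 15, generated from 13 as in step 6, is transmetalated with ZnCl2 to chloro({2-methyl-4-[(triisopropylsilyl)oxy]butan-2-yl}oxyethynyl)zinc F5. Negishi coupling of F4 with F5, catalysed by PdCl2(DPEphos) (reduced in the flask to zerovalent palladium) in THF at 23 °C, should give 16 without a polar cosolvent.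

Step 15. What may go wrong:
- O-acylation may compete with C-acylation;
- acid may cleave the methylene bridge;
- ring C may open and re-close through the C5 oxygen.

Fallback: it sets out from 29 and comes back at 30. A Houben–Hoesch reaction of 29 with isobutyronitrile, ZnCl2 and HCl gas in Et2O at 0 °C cannot acylate oxygen and should give the ketiminium salt 1-{2,4,6-trihydroxy-3-methyl-5-[(5,7-dihydroxy-2,2,6-trimethyl-4-oxochroman-8-yl)methyl]phenyl}-2-methylpropan-1-iminium chloride F6. Warming F6 in water hydrolyses it to 30.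

**Further compounds**

F1 | step 12 | 5,7-dihydroxy-2,2,6-trimethylchroman-4-one | Cc1c(O)cc2OC(C)(C)CC(=O)c2c1O
F2 | step 12 | 8-[(dimethylamino)methyl]-5,7-dihydroxy-2,2,6-trimethylchroman-4-one | Cc1c(O)c(CN(C)C)c2OC(C)(C)CC(=O)c2c1O
F3 | step 12 | 1-(2,4,6-trihydroxy-3-methylphenyl)-2-methylpropan-1-one | Cc1c(O)cc(O)c(C(=O)C(C)C)c1O
F4 | step 6 | 2-(chloromethyl)-4-methyl-1,3,5-tris(methoxymethoxy)benzene | ClCc1c(OCOC)c(C)c(OCOC)cc1OCOC
F5 | step 6 | chloro({2-methyl-4-[(triisopropylsilyl)oxy]butan-2-yl}oxyethynyl)zinc | Cl[Zn]C#COC(C)(C)CCO[Si](C(C)C)(C(C)C)C(C)C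
F6 | step 15 | 1-{2,4,6-trihydroxy-3-methyl-5-[(5,7-dihydroxy-2,2,6-trimethyl-4-oxochroman-8-yl)methyl]phenyl}-2-methylpropan-1-iminium chloride | Cc1c(O)c(Cc2c(O)c(C)c(O)c3c2OC(C)(C)CC3=O)c(O)c(C(=[NH2+])C(C)C)c1O.[Cl-]
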